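**Plan**
Numbering used below: C1 = ring C=O, C2 (bears C7H2–O) = C3, C4 = CH–O‑tigloyl, C5 = CH–isopropyl, C6 = CH–OH. The retrosynthesis cuts, in order, the C7–O ester, the C2–C7 bond, the C6–O bond and the C4 ester (exchanged for a benzoate), then the ring at C2=C3 and C5–C6 in one operation.
Enabling feature: C6–C1(=O)–C2 are the alpha‑carbon, carbonyl and alpha'‑carbon of one ketone (a 1,3‑dinucleophile). C3–C4–C5 is an enal unit (C3 = CHO, C5 = beta‑carbon) whose alpha‑carbon C4 carries the oxygen, so the six‑membered carbocycle is a ketone/enal [3+3] annulation product with C4 open to enamine chemistry.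
Forward: enal + tert‑butyl acetoacetate give, in one flask, Michael addition (C5–C6), enamine benzoyloxylation (C4–O), aldol condensation (C2=C3) and decarboxylation. Then benzoate → tiglate, C6 hydroxylation, C7 hydroxymethylation, C7 tiglate.
Stereochemistry: one (R)‑diphenylprolinol silyl ether sets C5 (iminium face) and C4 (enamine face) by syn addition across the E‑enal, which is the cis C4–O/C5–isopropyl relation. The C6–OH enters anti to both under substrate control.

Key step: step 1

Remark: the enal, tert‑butyl acetoacetate, tigloyl chloride, dibenzoyl peroxide and the (R)‑prolinol silyl ether are taken as commercial.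

**Step 1**
Reactants: 1 (2E)-4-methylpent-2-enal; 2 tert-butyl 3-oxobutanoate
Product: 7 (1S,6S)-4-oxo-6-(propan-2-yl)cyclohex-2-en-1-yl benzoate, via Michael adduct 3 (not isolated), via benzoyloxy aldehyde 4 (not isolated), via cyclohexenone tert-butyl ester 5 (not isolated), via keto acid 6 (not isolated)
Conditions: (R)-2-[diphenyl(trimethylsilyloxy)methyl]pyrrolidine (10 mol%), PhCO2H (10 mol%), toluene, 0 °C to rt; then (PhCO2)2 (added once 1 is consumed), 0 °C; then p-TsOH·H2O (30 mol%), 70 °C
Reagents that add atoms: dibenzoyl peroxide, O=C(OOC(=O)c1ccccc1)c1ccccc1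
Why: Proposed new method: the (R)-amine condenses with 1 to an E-iminium ion whose unshielded face takes up the doubly activated carbon of 2 at C5 (iminium Michael addition); the enamine that results, or re-forms from released aldehyde 3, attacks the O–O bond of the peroxide at C4 from the same unshielded face to give 4, and TsOH then drives intramolecular aldol condensation, loss of 2-methylpropene and decarboxylation. The closest known reaction types are the amine-catalysed Michael addition of beta-keto esters to enals with acid-induced Robinson-type closure, the amine-catalysed alpha-benzoyloxylation of aldehydes with dibenzoyl peroxide, and iminium–enamine cascades that add a nucleophile and an electrophile across an enal; new is their union in one flask. The six-membered ring closes by a 6-(enolendo)-exo-trig aldol addition of the methyl-ketone enol carbon C2 to the aldehyde carbon C3, and dehydration gives the C2=C3 bond. C5 is set by catalyst-controlled attack on the iminium face and C4 by catalyst-controlled attack of the enamine on the peroxide; both groups add to the same face of the E-alkene, which is the cis relation of benzoate and isopropyl in the ring. The step needs C-attack of 2 through its 1,3-dicarbonyl carbon, oxygenation at the aldehyde alpha-carbon and not at the beta-keto ester, and closure before C4 epimerises; these should be secured by the acidity of the 1,3-dicarbonyl position, by the higher nucleophilicity of the enamine over the hindered neutral enol, and by the fast intramolecular reaction of the electron-poor alpha-acyloxy aldehyde.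

**Step 2**
Reactants: 7 (1S,6S)-4-oxo-6-(propan-2-yl)cyclohex-2-en-1-yl benzoate
Product: 8 (4S,5S)-4-hydroxy-5-(propan-2-yl)cyclohex-2-en-1-one
Conditions: K2CO3 (0.2 equiv), MeOH, 0 °C
Reagents that add atoms: none
Why: Base-catalysed transesterification of the allylic benzoate; with C6 still unsubstituted the alpha'-enolate has no leaving group in beta-position and no stereocenter is touched, so the cis relation from step 1 should be kept.

**Step 3**
Reactants: 8 (4S,5S)-4-hydroxy-5-(propan-2-yl)cyclohex-2-en-1-one; 9 (2E)-2-methylbut-2-enoyl chloride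
Product: 10 (1S,6S)-4-oxo-6-(propan-2-yl)cyclohex-2-en-1-yl (2E)-2-methylbut-2-enoate
Conditions: pyridine, 4-(dimethylamino)pyridine (cat.), CH2Cl2, 0 °C to rt
Reagents that add atoms: none
Why: Nucleophile-catalysed O-acylation through the acylpyridinium ion; only the O–H bond reacts, so C4 keeps its configuration, and the E-tigloyl geometry is the stable one.

**Step 4**
Reactants: 10 (1S,6S)-4-oxo-6-(propan-2-yl)cyclohex-2-en-1-yl (2E)-2-methylbut-2-enoate
Product: 13 (1S,5R,6R)-5-hydroxy-4-oxo-6-(propan-2-yl)cyclohex-2-en-1-yl (2E)-2-methylbut-2-enoate, via silyl dienol ether 11 (not isolated), via silyloxy ketone 12 (not isolated)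
Conditions: LiN(SiMe3)2, Me3SiCl, THF, −78 °C; mCPBA, CH2Cl2, −20 to 0 °C; 1 M HCl, THF, 0 °C
Reagents that add atoms: mCPBA, OOC(=O)c1cccc(Cl)c1; chlorotrimethylsilane, C[Si](C)(C)Cl (its silyl group is carried by 11 and 12 only)
Why: Rubottom oxidation: kinetic alpha'-deprotonation gives the cross-conjugated silyl dienol ether, whose electron-rich C1=C6 bond should be epoxidised on the face opposite the C5 isopropyl and C4 ester groups, so that silyl migration and acidic work-up leave the C6 hydroxyl trans to isopropyl.

**Step 5**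
Reactants: 13 (1S,5R,6R)-5-hydroxy-4-oxo-6-(propan-2-yl)cyclohex-2-en-1-yl (2E)-2-methylbut-2-enoate
Product: 14 (1S,5R,6R)-5-hydroxy-3-(hydroxymethyl)-4-oxo-6-(propan-2-yl)cyclohex-2-en-1-yl (2E)-2-methylbut-2-enoate
Conditions: aq. HCHO (37%), 4-(dimethylamino)pyridine (0.3 equiv), THF/H2O, rt
Reagents that add atoms: formaldehyde, C=O
Why: Morita–Baylis–Hillman reaction: the pyridine adds to C3, the enolate takes up formaldehyde at C2 and loss of the catalyst restores the enone; no stereocenter is formed and the weak base should leave ester and alpha-ketol intact.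

**Step 6**
Reactants: 14 (1S,5R,6R)-5-hydroxy-3-(hydroxymethyl)-4-oxo-6-(propan-2-yl)cyclohex-2-en-1-yl (2E)-2-methylbut-2-enoate; 9 (2E)-2-methylbut-2-enoyl chloride
Product: 15 (1S,5R,6R)-5-hydroxy-3-({[(2E)-2-methylbut-2-enoyl]oxy}methyl)-4-oxo-6-(propan-2-yl)cyclohex-2-en-1-yl (2E)-2-methylbut-2-enoate
Conditions: 2,4,6-collidine, CH2Cl2, −40 to −20 °C
Reagents that add atoms: none
Why: Kinetically selective O-acylation of the unhindered primary allylic alcohol over the secondary alpha-ketol hydroxyl, which is flanked by isopropyl and hydrogen-bonded to the C1 carbonyl; the hindered, non-nucleophilic base should avoid allylic (SN2') attack on the new 2-(acyloxymethyl)enone.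

**Compound list**
1 | (2E)-4-methylpent-2-enal | CC(C)/C=C/C=O | starting material
2 | tert-butyl 3-oxobutanoate | CC(=O)CC(=O)OC(C)(C)C | starting material
3 | tert-butyl (3R)-2-acetyl-5-oxo-3-(propan-2-yl)pentanoate (C2 epimers, in equilibrium with its cyclic hemiacetal) | O=CC[C@H](C(C)C)C(C(C)=O)C(=O)OC(C)(C)C | intermediate
4 | tert-butyl (3R,4R)-2-acetyl-4-(benzoyloxy)-5-oxo-3-(propan-2-yl)pentanoate | O=C[C@H](OC(=O)c1ccccc1)[C@H](C(C)C)C(C(C)=O)C(=O)OC(C)(C)C | intermediate
5 | tert-butyl (5S,6R)-5-(benzoyloxy)-2-oxo-6-(propan-2-yl)cyclohex-3-ene-1-carboxylate | C1=C[C@H](OC(=O)c2ccccc2)[C@H](C(C)C)C(C(=O)OC(C)(C)C)C1=O | intermediate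
6 | (5S,6R)-5-(benzoyloxy)-2-oxo-6-(propan-2-yl)cyclohex-3-ene-1-carboxylic acid | C1=C[C@H](OC(=O)c2ccccc2)[C@H](C(C)C)C(C(=O)O)C1=O | intermediate
7 | (1S,6S)-4-oxo-6-(propan-2-yl)cyclohex-2-en-1-yl benzoate | C1=C[C@H](OC(=O)c2ccccc2)[C@H](C(C)C)CC1=O | intermediate
8 | (4S,5S)-4-hydroxy-5-(propan-2-yl)cyclohex-2-en-1-one | C1=C[C@H](O)[C@H](C(C)C)CC1=O | intermediate
9 | (2E)-2-methylbut-2-enoyl chloride (tigloyl chloride) | C/C=C(\C)C(Cl)=O | starting material
10 | (1S,6S)-4-oxo-6-(propan-2-yl)cyclohex-2-en-1-yl (2E)-2-methylbut-2-enoate | C1=C[C@H](OC(=O)/C(C)=C/C)[C@H](C(C)C)CC1=O | intermediate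
11 | (1S,6R)-6-(propan-2-yl)-4-[(trimethylsilyl)oxy]cyclohexa-2,4-dien-1-yl (2E)-2-methylbut-2-enoate | C1=C[C@H](OC(=O)/C(C)=C/C)[C@H](C(C)C)C=C1O[Si](C)(C)C | intermediate
12 | (1S,5R,6S)-4-oxo-6-(propan-2-yl)-5-[(trimethylsilyl)oxy]cyclohex-2-en-1-yl (2E)-2-methylbut-2-enoate | C1=C[C@H](OC(=O)/C(C)=C/C)[C@H](C(C)C)[C@@H](O[Si](C)(C)C)C1=O | intermediate
13 | (1S,5R,6R)-5-hydroxy-4-oxo-6-(propan-2-yl)cyclohex-2-en-1-yl (2E)-2-methylbut-2-enoate | C1=C[C@H](OC(=O)/C(C)=C/C)[C@H](C(C)C)[C@@H](O)C1=O | intermediate
14 | (1S,5R,6R)-5-hydroxy-3-(hydroxymethyl)-4-oxo-6-(propan-2-yl)cyclohex-2-en-1-yl (2E)-2-methylbut-2-enoate | OCC1=C[C@H](OC(=O)/C(C)=C/C)[C@H](C(C)C)[C@@H](O)C1=O | intermediate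
15 | (1S,5R,6R)-5-hydroxy-3-({[(2E)-2-methylbut-2-enoyl]oxy}methyl)-4-oxo-6-(propan-2-yl)cyclohex-2-en-1-yl (2E)-2-methylbut-2-enoate | C/C=C(\C)C(=O)OCC1=C[C@H](OC(=O)/C(C)=C/C)[C@H](C(C)C)[C@@H](O)C1=O | target

Total step count: 6. Longest linear sequence: 6 steps (from 1 and 2 to 15).

**Steps most likely to fail**

Step 1. The risks are oxidative loss of the secondary amine by the peroxide before the enamine is intercepted, stalling of the oxygenation because aldehyde 3 rests as its cyclic hemiacetal, and acid-induced enolisation or acyl migration that erodes the C4 configuration during ring closure. The fallback uses known reaction types only. It sets out from 1 and 2: the same amine and then TsOH, without peroxide, should give (5S)-5-(propan-2-yl)cyclohex-2-en-1-one F1 through 3 by Michael addition, aldol condensation and decarboxylation. Isopropenyl acetate with catalytic TsOH converts F1 into the linear dienyl acetate (5S)-5-(propan-2-yl)cyclohexa-1,3-dien-1-yl acetate F2. mCPBA should oxidise F2 at C4 on the face away from the isopropyl group to the trans alcohol (4R,5S)-4-hydroxy-5-(propan-2-yl)cyclohex-2-en-1-one F3. A Mitsunobu reaction with benzoic acid (PPh3, diisopropyl azodicarboxylate, THF) inverts C4 and comes back to the route at 7.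

Step 5. The risks are slow turnover of the Morita–Baylis–Hillman cycle at a beta-carbon flanked by the C4 ester, and competing base-induced hydroxymethylation or epimerisation at C6 over the long reaction time. The fallback sets out from 13: alpha-iodination (I2, pyridine, CH2Cl2), in which the enolate is trapped fast and irreversibly, should give (1R,5R,6R)-5-hydroxy-3-iodo-4-oxo-6-(propan-2-yl)cyclohex-2-en-1-yl (2E)-2-methylbut-2-enoate F4. Stille coupling of F4 with (tributylstannyl)methanol and Pd(PPh3)4 (zerovalent palladium) in dioxane at 80 °C installs the hydroxymethyl group and comes back at 14.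

Step 4. The risks are competing deprotonation at the gamma-methyl of the tiglate or at C4, acyl transfer to the enolate oxygen, and incomplete facial control in the epoxidation. The fallback sets out from 10 and avoids strong base and silyl enol ethers: alpha'-acetoxylation with Mn(OAc)3·2H2O in benzene at reflux should place the acetate anti to the isopropyl group and give (1S,5R,6S)-5-(acetyloxy)-4-oxo-6-(propan-2-yl)cyclohex-2-en-1-yl (2E)-2-methylbut-2-enoate F5. Selective methanolysis of the activated alpha-keto acetate (K2CO3 cat., MeOH, 0 °C), which the hindered conjugated tiglate should outlast, comes back at 13.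

**Further compounds**
F1 | step 1 | (5S)-5-(propan-2-yl)cyclohex-2-en-1-one | C1=CC[C@H](C(C)C)CC1=O
F2 | step 1 | (5S)-5-(propan-2-yl)cyclohexa-1,3-dien-1-yl acetate | CC(=O)OC1=CC=C[C@H](C(C)C)C1
F3 | step 1 | (4R,5S)-4-hydroxy-5-(propan-2-yl)cyclohex-2-en-1-one | C1=C[C@@H](O)[C@H](C(C)C)CC1=O
F4 | step 5 | (1R,5R,6R)-5-hydroxy-3-iodo-4-oxo-6-(propan-2-yl)cyclohex-2-en-1-yl (2E)-2-methylbut-2-enoate | IC1=C[C@H](OC(=O)/C(C)=C/C)[C@H](C(C)C)[C@@H](O)C1=O
F5 | step 4 | (1S,5R,6S)-5-(acetyloxy)-4-oxo-6-(propan-2-yl)cyclohex-2-en-1-yl (2E)-2-methylbut-2-enoate | C1=C[C@H](OC(=O)/C(C)=C/C)[C@H](C(C)C)[C@@H](OC(C)=O)C1=O
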